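The cyclohexane ring (C1 with CO2H, C2 with the side chain, C3 with the gem-dimethyl group, C4–C6 methylenes) is cut into the C2=C3 trisubstituted alkene of (R)-linalool, which also brings the chromene carbinol carbon, and a cyclobut-1-enecarbonyl unit (C4, C5, C6, C1 and the carboxyl carbon). A sensitised [2+2] photocycloaddition under oxazolidinone auxiliary control joins C1–C2 and C3–C4 at once to a bicyclo[2.2.0]hexane. The strain of its central C1–C4 bond then drives reductive opening by SmI2 to the saturated ring without any hydrogenation. O-Arylation, methylenation and ring-closing metathesis then build the chromene.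

Key step: step 2

Assumption: 1, 2, 5 and 10 are bought, and (R)-linalool is used in enantiomerically pure form; ring atoms keep the target numbering C1–C6 throughout, which is also the bicyclo[2.2.0]hexane numbering of 6.

Step 1
Reactants: 1 cyclobut-1-ene-1-carboxylic acid; 2 4-benzyl-5,5-dimethyl-1,3-oxazolidin-2-one, of the handedness that delivers the (1R,2S,4S) bicycle in step 2
Product: 4 4-benzyl-3-(cyclobut-1-ene-1-carbonyl)-5,5-dimethyl-1,3-oxazolidin-2-one, via cyclobut-1-ene-1-carbonyl chloride 3 (not isolated)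
Conditions: (COCl)2, DMF (cat.), CH2Cl2, 0 °C to rt; then 2 premetalated with n-BuLi, THF, −78 °C to 0 °C
Reagents that add atoms: none
Why: N-acylation of the lithiated oxazolidinone by the acid chloride (acyl substitution) should give the enoyl imide; no stereocentre is formed.

Step 2
Reactants: 4 4-benzyl-3-(cyclobut-1-ene-1-carbonyl)-5,5-dimethyl-1,3-oxazolidin-2-one; 5 (R)-linalool, (3R)-3,7-dimethylocta-1,6-dien-3-ol
Product: 6 4-benzyl-3-{(1R,2S,4S)-2-[(3R)-3-hydroxy-3-methylpent-4-en-1-yl]-3,3-dimethylbicyclo[2.2.0]hexane-1-carbonyl}-5,5-dimethyl-1,3-oxazolidin-2-one (side chain exo)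
Conditions: 5 (3 equiv), MgBr2·OEt2 (1.1 equiv), xanthone (10 mol%), CH2Cl2, hν 350 nm, −40 °C
Reagents that add atoms: none
Why: Xanthone transfers triplet energy to the MgBr2-chelated enoyl imide 4, whose π,π* triplet adds to the electron-rich C6=C7 alkene of 5 through a 1,4-biradical that closes to the cyclobutane; this is the enone/enoate–alkene [2+2] photocycloaddition, the reaction type by which cyclobut-1-enecarboxylic acid derivatives give bicyclo[2.2.0]hexanes. The one ring formed, the new cyclobutane, closes by bonds C1–C2 and C4–C3 across both double bonds in the fused, necessarily cis mode. C1 and C4 are set by the face of the cyclobutene that is attacked, which the benzyl group of the appropriate auxiliary enantiomer should dictate by covering the other face in the s-trans N,O-chelate; C2 is set by the side chain taking the exo position, away from the second four-membered ring. Regioselectivity (head-to-tail: the quaternary C1 bonds to the CH terminus and C4–H to the CMe2 terminus) is needed and is secured because the other orientation would join two fully substituted carbons. Chemoselectivity for the trisubstituted alkene over the vinyl group is needed and rests on its higher electron density, on the tertiary radical formed after the first bond and on the screening of the vinyl group by the quaternary carbinol carbon; the excess of 5 suppresses dimerisation of 4.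

Step 3
Reactants: 6 4-benzyl-3-{(1R,2S,4S)-2-[(3R)-3-hydroxy-3-methylpent-4-en-1-yl]-3,3-dimethylbicyclo[2.2.0]hexane-1-carbonyl}-5,5-dimethyl-1,3-oxazolidin-2-one
Product: 7 4-benzyl-3-{(1R,2R)-2-[(3R)-3-hydroxy-3-methylpent-4-en-1-yl]-3,3-dimethylcyclohexane-1-carbonyl}-5,5-dimethyl-1,3-oxazolidin-2-one (cis C1 epimer expected to predominate)
Conditions: SmI2 (2.2 equiv), t-BuOH (2 equiv), THF, −78 °C to −20 °C
Reagents that add atoms: none
Why: Single-electron transfer to the samarium-chelated imide carbonyl gives a ketyl-type radical anion that cleaves the aligned, highly strained central C1–C4 bond (reductive fragmentation of strained cycloalkyl carbonyl compounds); the C4 radical is reduced and protonated to CH2, the enolate is protonated at C1 mainly from the face away from the side chain (cis, corrected in step 4), and C2 is untouched.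

Step 4
Reactants: 7 4-benzyl-3-{(1R,2R)-2-[(3R)-3-hydroxy-3-methylpent-4-en-1-yl]-3,3-dimethylcyclohexane-1-carbonyl}-5,5-dimethyl-1,3-oxazolidin-2-one
Product: 9 (1S,2R)-2-[(3R)-3-hydroxy-3-methylpent-4-en-1-yl]-3,3-dimethylcyclohexane-1-carboxylic acid, via trans methyl ester 8 (not isolated)
Conditions: NaOMe (3 equiv), MeOH, 0 °C to 60 °C; then NaOH, H2O, 60 °C; then HCl (aq) to pH 3
Reagents that add atoms: sodium hydroxide, [Na+].[OH-]
Why: Methanolysis removes the auxiliary at the exocyclic carbonyl (the gem-dimethyl group of the oxazolidinone blocks attack on its ring carbonyl), methoxide equilibrates the enolisable C1 centre to the trans-diequatorial ester so that thermodynamic control sets C1 as S, and saponification gives the acid.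

Step 5
Reactants: 9 (1S,2R)-2-[(3R)-3-hydroxy-3-methylpent-4-en-1-yl]-3,3-dimethylcyclohexane-1-carboxylic acid; 10 2,6-difluoro-4-methylbenzaldehyde
Product: 11 (1S,2R)-2-[(3R)-3-(3-fluoro-2-formyl-5-methylphenoxy)-3-methylpent-4-en-1-yl]-3,3-dimethylcyclohexane-1-carboxylic acid
Conditions: KN(SiMe3)2 (2.2 equiv), THF, 0 °C; then 10 (1.5 equiv), DMF, 0 °C to rt; then HCl (aq) to pH 3–4 at 0 °C
Reagents that add atoms: none
Why: Nucleophilic aromatic substitution of a fluoride activated by the ortho-formyl group by the potassium tertiary alkoxide (the carboxylate stays inert); the carbinol C–O bond is not broken, so the R centre from linalool is kept.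

Step 6
Reactants: 11 (1S,2R)-2-[(3R)-3-(3-fluoro-2-formyl-5-methylphenoxy)-3-methylpent-4-en-1-yl]-3,3-dimethylcyclohexane-1-carboxylic acid
Product: 13 (1S,2R)-2-[(3R)-3-(2-formyl-3-hydroxy-5-methylphenoxy)-3-methylpent-4-en-1-yl]-3,3-dimethylcyclohexane-1-carboxylic acid, via sulfonylethyl aryl ether 12 (not isolated)
Conditions: MeSO2CH2CH2OH (1.5 equiv), NaH (3.5 equiv), DMF, 0 °C to rt; then HCl (aq) to pH 3–4
Reagents that add atoms: 2-(methylsulfonyl)ethanol, OCCS(C)(=O)=O
Why: A second nucleophilic aromatic substitution at the remaining activated fluoride by the sulfonylethoxide gives an aryl ether that loses methyl vinyl sulfone by E1cB elimination and so unmasks the phenol.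

Step 7
Reactants: 13 (1S,2R)-2-[(3R)-3-(2-formyl-3-hydroxy-5-methylphenoxy)-3-methylpent-4-en-1-yl]-3,3-dimethylcyclohexane-1-carboxylic acid
Product: 14 (1S,2R)-2-[(3R)-3-(2-ethenyl-3-hydroxy-5-methylphenoxy)-3-methylpent-4-en-1-yl]-3,3-dimethylcyclohexane-1-carboxylic acid
Conditions: Ph3PCH3Br (4.5 equiv), KOtBu (4.5 equiv), THF, 0 °C to rt; then HCl (aq) to pH 3–4
Reagents that add atoms: methyltriphenylphosphonium bromide, C[P+](c1ccccc1)(c1ccccc1)c1ccccc1.[Br-]
Why: Wittig methylenation of the aldehyde should give the styrene; the excess ylide covers the phenol and acid protons, and no stereocentre is involved.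

Step 8
Reactants: 14 (1S,2R)-2-[(3R)-3-(2-ethenyl-3-hydroxy-5-methylphenoxy)-3-methylpent-4-en-1-yl]-3,3-dimethylcyclohexane-1-carboxylic acid
Product: 15 (1S,2R)-2-{2-[(2R)-5-hydroxy-2,7-dimethyl-2H-chromen-2-yl]ethyl}-3,3-dimethylcyclohexane-1-carboxylic acid
Conditions: second-generation Grubbs catalyst RuCl2(=CHPh)(PCy3)(H2IMes) (5 mol%), CH2Cl2, 40 °C
Reagents that add atoms: none
Why: Ring-closing metathesis of the styrene with the vinyl group on the quaternary carbinol carbon closes the six-membered pyran ring with loss of ethene; no stereocentre is touched.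

Compound list
1 | cyclobut-1-ene-1-carboxylic acid | OC(=O)C1=CCC1 | starting material
2 | 4-benzyl-5,5-dimethyl-1,3-oxazolidin-2-one (one enantiomer; the auxiliary is drawn without its configuration here and in 4, 6 and 7) | O=C1NC(Cc2ccccc2)C(C)(C)O1 | starting material
3 | cyclobut-1-ene-1-carbonyl chloride | O=C(Cl)C1=CCC1 | intermediate (not isolated)
4 | 4-benzyl-3-(cyclobut-1-ene-1-carbonyl)-5,5-dimethyl-1,3-oxazolidin-2-one | O=C(C1=CCC1)N1C(Cc2ccccc2)C(C)(C)OC1=O | intermediate
5 | (R)-linalool, (3R)-3,7-dimethylocta-1,6-dien-3-ol | O[C@](C)(CCC=C(C)C)C=C | starting material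
6 | 4-benzyl-3-{(1R,2S,4S)-2-[(3R)-3-hydroxy-3-methylpent-4-en-1-yl]-3,3-dimethylbicyclo[2.2.0]hexane-1-carbonyl}-5,5-dimethyl-1,3-oxazolidin-2-one | O[C@](C)(CC[C@@H]1[C@@]2(C(=O)N3C(Cc4ccccc4)C(C)(C)OC3=O)CC[C@H]2C1(C)C)C=C | intermediate
7 | 4-benzyl-3-{(1R,2R)-2-[(3R)-3-hydroxy-3-methylpent-4-en-1-yl]-3,3-dimethylcyclohexane-1-carbonyl}-5,5-dimethyl-1,3-oxazolidin-2-one | O[C@](C)(CC[C@@H]1[C@H](C(=O)N2C(Cc3ccccc3)C(C)(C)OC2=O)CCCC1(C)C)C=C | intermediate
8 | methyl (1S,2R)-2-[(3R)-3-hydroxy-3-methylpent-4-en-1-yl]-3,3-dimethylcyclohexane-1-carboxylate | O[C@](C)(CC[C@@H]1[C@@H](C(=O)OC)CCCC1(C)C)C=C | intermediate (not isolated)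
9 | (1S,2R)-2-[(3R)-3-hydroxy-3-methylpent-4-en-1-yl]-3,3-dimethylcyclohexane-1-carboxylic acid | O[C@](C)(CC[C@@H]1[C@@H](C(=O)O)CCCC1(C)C)C=C | intermediate
10 | 2,6-difluoro-4-methylbenzaldehyde | Cc1cc(F)c(C=O)c(F)c1 | starting material
11 | (1S,2R)-2-[(3R)-3-(3-fluoro-2-formyl-5-methylphenoxy)-3-methylpent-4-en-1-yl]-3,3-dimethylcyclohexane-1-carboxylic acid | Cc1cc(F)c(C=O)c(c1)O[C@](C)(CC[C@@H]1[C@@H](C(=O)O)CCCC1(C)C)C=C | intermediate
12 | (1S,2R)-2-[(3R)-3-{2-formyl-5-methyl-3-[2-(methylsulfonyl)ethoxy]phenoxy}-3-methylpent-4-en-1-yl]-3,3-dimethylcyclohexane-1-carboxylic acid | Cc1cc(OCCS(C)(=O)=O)c(C=O)c(c1)O[C@](C)(CC[C@@H]1[C@@H](C(=O)O)CCCC1(C)C)C=C | intermediate (not isolated)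
13 | (1S,2R)-2-[(3R)-3-(2-formyl-3-hydroxy-5-methylphenoxy)-3-methylpent-4-en-1-yl]-3,3-dimethylcyclohexane-1-carboxylic acid | Cc1cc(O)c(C=O)c(c1)O[C@](C)(CC[C@@H]1[C@@H](C(=O)O)CCCC1(C)C)C=C | intermediate
14 | (1S,2R)-2-[(3R)-3-(2-ethenyl-3-hydroxy-5-methylphenoxy)-3-methylpent-4-en-1-yl]-3,3-dimethylcyclohexane-1-carboxylic acid | Cc1cc(O)c(C=C)c(c1)O[C@](C)(CC[C@@H]1[C@@H](C(=O)O)CCCC1(C)C)C=C | intermediate
15 | (1S,2R)-2-{2-[(2R)-5-hydroxy-2,7-dimethyl-2H-chromen-2-yl]ethyl}-3,3-dimethylcyclohexane-1-carboxylic acid | Cc1cc(O)c2c(c1)O[C@](C)(CC[C@@H]1[C@@H](C(=O)O)CCCC1(C)C)C=C2 | target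

Total step count: 8. Longest linear sequence: 8 steps (1 to 15).

Steps most likely to fail

Step 2. What may go wrong: loss of stereocontrol at C2, either by attack on the wrong face of the cyclobutene (the s-cis chelate would expose the opposite face) or by endo placement of the side chain; some cycloaddition at the vinyl group is also possible. The fallback sets out from 7 and comes back at 9. The material is taken through step 3 as the mixture of C2 epimers. In place of step 4, 7 is treated with KN(SiMe3)2 in THF (0 °C to rt), so that the tertiary alkoxide displaces the auxiliary intramolecularly and, after equilibration at C1, gives the trans-fused seven-membered lactone (3R,5aR,9aS)-3-ethenyl-3,6,6-trimethyl-4,5,5a,6,7,8,9,9a-octahydro-2-benzoxepin-1(3H)-one F1. In F1 the carbinol carbon of linalool and C2 lie in one ring, so the lactone with the wrong C2 configuration is a rigid diastereomer that should be removable by chromatography or crystallisation. NaOH in aqueous methanol at 60 °C then opens F1 to 9. The configuration at C2 is then secured by relay from the existing carbinol centre and not by the auxiliary.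

Step 3. What may go wrong: electron transfer to the imide carbonyl may be slow, or the opened imide may be reduced further with loss of the auxiliary. The fallback sets out from 6 and comes back at 9. LiBH4 with one equivalent of MeOH in THF at 0 °C removes the auxiliary reductively and gives the primary alcohol (3R)-5-[(1R,2S,4S)-1-(hydroxymethyl)-3,3-dimethylbicyclo[2.2.0]hexan-2-yl]-3-methylpent-1-en-3-ol F2. Oxidation with the triacetoxyperiodinane DMP (NaHCO3, CH2Cl2) gives the bridgehead aldehyde (1R,2S,4S)-2-[(3R)-3-hydroxy-3-methylpent-4-en-1-yl]-3,3-dimethylbicyclo[2.2.0]hexane-1-carbaldehyde F3. Its ketyl should form readily with SmI2 (THF, −78 °C) and fragment as strained cycloalkyl aldehydes and ketones do. Brief treatment with DBU gives the trans aldehyde (1S,2R)-2-[(3R)-3-hydroxy-3-methylpent-4-en-1-yl]-3,3-dimethylcyclohexane-1-carbaldehyde F4. Pinnick oxidation (NaClO2, NaH2PO4, 2-methylbut-2-ene, t-BuOH/H2O) then leads to 9.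

Step 5. What may go wrong: reversible addition of the hindered alkoxide to the formyl group followed by hydride transfer between aldehyde molecules (Tishchenko-type), or substitution too slow to compete. The fallback sets out from 9 and comes back at 13. The dipotassium salt of 9 (KN(SiMe3)2, THF/DMF) is arylated with 2,6-difluoro-4-methylbenzonitrile, whose nitrile activates more strongly and cannot trap the alkoxide, to give (1S,2R)-2-[(3R)-3-(2-cyano-3-fluoro-5-methylphenoxy)-3-methylpent-4-en-1-yl]-3,3-dimethylcyclohexane-1-carboxylic acid F5. KOH in DMSO/H2O at 80 °C exchanges the second fluoride for hydroxyl and gives (1S,2R)-2-[(3R)-3-(2-cyano-3-hydroxy-5-methylphenoxy)-3-methylpent-4-en-1-yl]-3,3-dimethylcyclohexane-1-carboxylic acid F6. Reduction with i-Bu2AlH (excess, toluene, −78 °C; carboxylate and phenoxide are held as aluminium salts) and hydrolysis of the aldimine with dilute acid give aldehyde 13, and the route continues with step 7.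

Further compounds
F1 | step 2 | (3R,5aR,9aS)-3-ethenyl-3,6,6-trimethyl-4,5,5a,6,7,8,9,9a-octahydro-2-benzoxepin-1(3H)-one | O=C1O[C@@](C)(C=C)CC[C@@H]2[C@@H]1CCCC2(C)C
F2 | step 3 | (3R)-5-[(1R,2S,4S)-1-(hydroxymethyl)-3,3-dimethylbicyclo[2.2.0]hexan-2-yl]-3-methylpent-1-en-3-ol | O[C@](C)(CC[C@@H]1[C@@]2(CO)CC[C@H]2C1(C)C)C=C
F3 | step 3 | (1R,2S,4S)-2-[(3R)-3-hydroxy-3-methylpent-4-en-1-yl]-3,3-dimethylbicyclo[2.2.0]hexane-1-carbaldehyde | O[C@](C)(CC[C@@H]1[C@@]2(C=O)CC[C@H]2C1(C)C)C=C
F4 | step 3 | (1S,2R)-2-[(3R)-3-hydroxy-3-methylpent-4-en-1-yl]-3,3-dimethylcyclohexane-1-carbaldehyde | O[C@](C)(CC[C@@H]1[C@@H](C=O)CCCC1(C)C)C=C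
F5 | step 5 | (1S,2R)-2-[(3R)-3-(2-cyano-3-fluoro-5-methylphenoxy)-3-methylpent-4-en-1-yl]-3,3-dimethylcyclohexane-1-carboxylic acid | Cc1cc(F)c(C#N)c(c1)O[C@](C)(CC[C@@H]1[C@@H](C(=O)O)CCCC1(C)C)C=C
F6 | step 5 | (1S,2R)-2-[(3R)-3-(2-cyano-3-hydroxy-5-methylphenoxy)-3-methylpent-4-en-1-yl]-3,3-dimethylcyclohexane-1-carboxylic acid | Cc1cc(O)c(C#N)c(c1)O[C@](C)(CC[C@@H]1[C@@H](C(=O)O)CCCC1(C)C)C=C
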